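**Retrosynthetic overview**
1. Target 16 ← selective O-acetylation of bicyclic triol 15.
2. 15 ← one light-driven decarboxylative radical bicyclisation of acyclic carboxylate 14: C4–C5 closes ring A, then C9–C10 closes ring B, and the allylic sulfone on C7 leaves to fix the C7=C8 alkene (labdane numbering).
3. 14 ← lactone 13 ← triol 12 ← α-hydroxy ketone 11 (chelation-controlled reduction sets C2) ← β-keto sulfone 10.
4. 10 ← C1–C2 bond by acylating lithiated bis-sulfone 7 with D-pantolactone 8, which supplies C2–C4, the gem-dimethyl group and the only bought stereocentre (C3); its CH2O carbon later leaves as CO2.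
5. 7 ← geranyl acetate 1 by two rounds of ene-chlorination/sulfination around one prenylation with 4.

Assumption: the chloride- and sulfone-bearing sp3 carbons of the chain (C-6 in 2, C-10 in 6, C-8 from 5 on, C-12 in 10) are carried as epimer mixtures and left unspecified in the SMILES, since all are destroyed before 15.

**Step 1**
Reactants: 1 geranyl acetate
Product: 2 (2E)-6-chloro-3,7-dimethylocta-2,7-dien-1-yl acetate
Conditions: Ca(OCl)2, CO2 (dry ice), CH2Cl2/H2O, 0 °C
Reagents that add atoms: calcium hypochlorite [Ca+2].[O-]Cl.[O-]Cl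
Why: Ene-type allylic chlorination by HOCl attacks only the electron-rich 6,7-alkene (the 2,3-alkene is deactivated by the allylic acetate) and moves it to the chain end, giving the secondary allylic chloride.

**Step 2**
Reactants: 2 (2E)-6-chloro-3,7-dimethylocta-2,7-dien-1-yl acetate
Product: 3 (2E,6E)-3,7-dimethyl-8-(phenylsulfonyl)octa-2,6-dien-1-yl acetate
Conditions: PhSO2Na (2 equiv), Bu4NI (10 mol %), DMF, 70 °C
Reagents that add atoms: sodium benzenesulfinate [Na+].[O-]S(=O)c1ccccc1
Why: SN2' displacement of the allylic chloride by the sulfur of sulfinate, with sulfinate-mediated 1,3-sulfonyl shift of any branched isomer, funnels to the more stable primary (E)-allylic sulfone.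

**Step 3**
Reactants: 3 (2E,6E)-3,7-dimethyl-8-(phenylsulfonyl)octa-2,6-dien-1-yl acetate; 4 prenyl bromide
Product: 5 (2E,6E)-3,7,11-trimethyl-8-(phenylsulfonyl)dodeca-2,6,10-trien-1-yl acetate
Conditions: LiN(SiMe3)2 (1.05 equiv), THF, −78 °C; then 4, −78 → −40 °C
Reagents that add atoms: none
Why: Biellmann/Julia-type alkylation of the sulfonyl-stabilised allylic carbanion at its α-carbon by SN2 on prenyl bromide, with the acetate untouched at −78 °C.

**Step 4**
Reactants: 5 (2E,6E)-3,7,11-trimethyl-8-(phenylsulfonyl)dodeca-2,6,10-trien-1-yl acetate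
Product: 6 (2E,6E)-10-chloro-3,7,11-trimethyl-8-(phenylsulfonyl)dodeca-2,6,11-trien-1-yl acetate
Conditions: Ca(OCl)2, CO2 (dry ice), CH2Cl2/H2O, 0 °C
Reagents that add atoms: calcium hypochlorite [Ca+2].[O-]Cl.[O-]Cl
Why: The same ene-type chlorination is selective for the terminal alkene, because the other two alkenes carry an electron-withdrawing allylic sulfone or acetate.

**Step 5**
Reactants: 6 (2E,6E)-10-chloro-3,7,11-trimethyl-8-(phenylsulfonyl)dodeca-2,6,11-trien-1-yl acetate
Product: 7 (2E,6E,10E)-3,7,11-trimethyl-8,12-bis(phenylsulfonyl)dodeca-2,6,10-trien-1-yl acetate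
Conditions: PhSO2Na (2 equiv), Bu4NI (10 mol %), DMF, 70 °C
Reagents that add atoms: sodium benzenesulfinate [Na+].[O-]S(=O)c1ccccc1
Why: SN2' sulfination as in step 2 gives the primary (E)-allylic sulfone at C-12, the handle for the next C–C bond.

**Step 6**
Reactants: 7 (2E,6E,10E)-3,7,11-trimethyl-8,12-bis(phenylsulfonyl)dodeca-2,6,10-trien-1-yl acetate; 8 D-(−)-pantolactone
Product: 10 (2E,6E,10E,14R)-14,16-dihydroxy-3,7,11,15,15-pentamethyl-13-oxo-8,12-bis(phenylsulfonyl)hexadeca-2,6,10-trien-1-yl acetate, via O-trimethylsilyl-pantolactone 9 (not isolated)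
Conditions: 8, HN(SiMe3)2 (0.6 equiv), Me3SiCl (2 mol %), 40 °C, evaporate; separately 7, LiN(SiMe3)2 (1.05 equiv), THF, −78 °C; add 9, −78 → −30 °C; then 1 M HCl, THF, 0 °C
Reagents that add atoms: none
Why: Acylation of a lithiated sulfone by a lactone (Claisen-type condensation held at the lithium hemiketalate): the base removes the more acidic, less hindered C-12 proton rather than the C-8 proton, the α-carbanion adds to the lactone carbonyl, and acidic work-up removes the silyl group to release the β-keto sulfone (largely as its cyclic hemiketal) with C-14 still R as bought.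

**Step 7**
Reactants: 10 (2E,6E,10E,14R)-14,16-dihydroxy-3,7,11,15,15-pentamethyl-13-oxo-8,12-bis(phenylsulfonyl)hexadeca-2,6,10-trien-1-yl acetate
Product: 11 (2E,6E,10E,14R)-14,16-dihydroxy-3,7,11,15,15-pentamethyl-13-oxo-8-(phenylsulfonyl)hexadeca-2,6,10-trien-1-yl acetate
Conditions: SmI2 (2.2 equiv), THF/MeOH, −78 °C; aq. NH4Cl
Reagents that add atoms: none
Why: Reductive desulfonylation of a β-keto sulfone by single-electron transfer (C–S cleavage to the samarium enolate, kinetic α-protonation by MeOH), while the isolated C-8 allylic sulfone is not reduced without HMPA and the 10E alkene stays out of conjugation in the cold.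

**Step 8**
Reactants: 11 (2E,6E,10E,14R)-14,16-dihydroxy-3,7,11,15,15-pentamethyl-13-oxo-8-(phenylsulfonyl)hexadeca-2,6,10-trien-1-yl acetate
Product: 12 (2E,6E,10E,13S,14R)-13,14,16-trihydroxy-3,7,11,15,15-pentamethyl-8-(phenylsulfonyl)hexadeca-2,6,10-trien-1-yl acetate
Conditions: Zn(BH4)2, Et2O/THF, −20 → 0 °C; aq. NH4Cl
Reagents that add atoms: none
Why: Chelation-controlled (Cram-chelate) reduction of the α-hydroxy ketone, in which zinc bridges the C-13 carbonyl and the C-14 hydroxyl and hydride enters anti to the quaternary substituent, sets 13S as the anti (erythro) diol.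

**Step 9**
Reactants: 12 (2E,6E,10E,13S,14R)-13,14,16-trihydroxy-3,7,11,15,15-pentamethyl-8-(phenylsulfonyl)hexadeca-2,6,10-trien-1-yl acetate
Product: 13 (2E,6E,10E)-12-[(2S,3R)-3-hydroxy-4,4-dimethyl-5-oxooxolan-2-yl]-3,7,11-trimethyl-8-(phenylsulfonyl)dodeca-2,6,10-trien-1-yl acetate
Conditions: TEMPO (20 mol %), PhI(OAc)2 (2.5 equiv), CH2Cl2, 25 °C
Reagents that add atoms: none
Why: Oxidative lactonisation of a 1,4-diol: the oxoammonium oxidant takes the primary alcohol selectively, the aldehyde is trapped by the C-13 hydroxyl as a lactol and oxidised on to the γ-lactone, which stores C-16 at the acid level.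

**Step 10**
Reactants: 13 (2E,6E,10E)-12-[(2S,3R)-3-hydroxy-4,4-dimethyl-5-oxooxolan-2-yl]-3,7,11-trimethyl-8-(phenylsulfonyl)dodeca-2,6,10-trien-1-yl acetate
Product: 15 (2R,3S,4aS,5R,8aS)-5-[(3E)-5-hydroxy-3-methylpent-3-en-1-yl]-1,1,4a,6-tetramethyl-1,2,3,4,4a,5,8,8a-octahydronaphthalene-2,3-diol, via cesium seco-carboxylate 14 (not isolated)
Conditions: CsOH·H2O (2.1 equiv), THF/H2O, 40 °C, evaporate; then 4CzIPN (2 mol %), degassed DMSO/H2O 9:1 (5 mM), 450 nm LEDs, 25 °C; aq. NH4Cl
Reagents that add atoms: none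
Why: Proposed new method: hydroxide opens the lactone (and cleaves the acetate) to the tertiary carboxylate, which excited 4CzIPN oxidises; loss of CO2 gives the C-4 radical (labdane numbering), which adds 6-endo to C-5; the C-10 radical then adds 6-endo to C-9 through a chair–chair transition state with the C-2 hydroxyl equatorial and the C-3 hydroxyl axial, so the bought C-3 centre and the C-2 centre derived from it set C-5, C-10, C-9 and the trans ring fusion; the C-8 radical finally expels PhSO2• from C-7, placing the alkene at C-7/C-8 only, and the reduced photocatalyst returns its electron to the sulfonyl radical; the closest known reaction types are photoredox decarboxylative radical allylation with allyl sulfones (intermolecular addition–fragmentation) and radical epoxypolyene bicyclisation mediated by trivalent titanium, whereas a decarboxylative polyene bicyclisation terminated by sulfonyl-radical β-fragmentation is not known.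

**Step 11**
Reactants: 15 (2R,3S,4aS,5R,8aS)-5-[(3E)-5-hydroxy-3-methylpent-3-en-1-yl]-1,1,4a,6-tetramethyl-1,2,3,4,4a,5,8,8a-octahydronaphthalene-2,3-diol
Product: 16 (2E)-5-[(1R,4aS,6R,7S,8aS)-6,7-dihydroxy-2,5,5,8a-tetramethyl-1,4,4a,5,6,7,8,8a-octahydronaphthalen-1-yl]-3-methylpent-2-en-1-yl acetate
Conditions: AcCl (1.05 equiv), 2,4,6-collidine, CH2Cl2, −78 °C
Reagents that add atoms: acetyl chloride CC(=O)Cl
Why: Chemoselective acylation of the unhindered primary allylic alcohol over the equatorial C-2 and the axial, neopentyl C-3 secondary alcohols.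

**Compound list**
1 | geranyl acetate, (2E)-3,7-dimethylocta-2,6-dien-1-yl acetate | CC(=O)OC/C=C(C)/CCC=C(C)C | starting material
2 | (2E)-6-chloro-3,7-dimethylocta-2,7-dien-1-yl acetate (racemic) | CC(=O)OC/C=C(C)/CCC(Cl)C(C)=C | intermediate
3 | (2E,6E)-3,7-dimethyl-8-(phenylsulfonyl)octa-2,6-dien-1-yl acetate | CC(=O)OC/C=C(C)/CC/C=C(C)/CS(=O)(=O)c1ccccc1 | intermediate
4 | prenyl bromide, 1-bromo-3-methylbut-2-ene | CC(C)=CCBr | starting material
5 | (2E,6E)-3,7,11-trimethyl-8-(phenylsulfonyl)dodeca-2,6,10-trien-1-yl acetate (racemic at C-8) | CC(=O)OC/C=C(C)/CC/C=C(C)/C(CC=C(C)C)S(=O)(=O)c1ccccc1 | intermediate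
6 | (2E,6E)-10-chloro-3,7,11-trimethyl-8-(phenylsulfonyl)dodeca-2,6,11-trien-1-yl acetate (diastereomer mixture) | CC(=O)OC/C=C(C)/CC/C=C(C)/C(CC(Cl)C(C)=C)S(=O)(=O)c1ccccc1 | intermediate
7 | (2E,6E,10E)-3,7,11-trimethyl-8,12-bis(phenylsulfonyl)dodeca-2,6,10-trien-1-yl acetate (racemic at C-8) | CC(=O)OC/C=C(C)/CC/C=C(C)/C(C/C=C(C)/CS(=O)(=O)c1ccccc1)S(=O)(=O)c1ccccc1 | intermediate
8 | D-(−)-pantolactone, (3R)-3-hydroxy-4,4-dimethyloxolan-2-one | CC1(C)COC(=O)[C@@H]1O | starting material
9 | O-trimethylsilyl-pantolactone, (3R)-4,4-dimethyl-3-(trimethylsilyloxy)oxolan-2-one | CC1(C)COC(=O)[C@@H]1O[Si](C)(C)C | intermediate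
10 | (2E,6E,10E,14R)-14,16-dihydroxy-3,7,11,15,15-pentamethyl-13-oxo-8,12-bis(phenylsulfonyl)hexadeca-2,6,10-trien-1-yl acetate (C-8/C-12 epimers; open form of the cyclic hemiketal) | CC(=O)OC/C=C(C)/CC/C=C(C)/C(C/C=C(C)/C(S(=O)(=O)c1ccccc1)C(=O)[C@H](O)C(C)(C)CO)S(=O)(=O)c1ccccc1 | intermediate
11 | (2E,6E,10E,14R)-14,16-dihydroxy-3,7,11,15,15-pentamethyl-13-oxo-8-(phenylsulfonyl)hexadeca-2,6,10-trien-1-yl acetate (C-8 epimers) | CC(=O)OC/C=C(C)/CC/C=C(C)/C(C/C=C(C)/CC(=O)[C@H](O)C(C)(C)CO)S(=O)(=O)c1ccccc1 | intermediate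
12 | (2E,6E,10E,13S,14R)-13,14,16-trihydroxy-3,7,11,15,15-pentamethyl-8-(phenylsulfonyl)hexadeca-2,6,10-trien-1-yl acetate (C-8 epimers) | CC(=O)OC/C=C(C)/CC/C=C(C)/C(C/C=C(C)/C[C@H](O)[C@H](O)C(C)(C)CO)S(=O)(=O)c1ccccc1 | intermediate
13 | (2E,6E,10E)-12-[(2S,3R)-3-hydroxy-4,4-dimethyl-5-oxooxolan-2-yl]-3,7,11-trimethyl-8-(phenylsulfonyl)dodeca-2,6,10-trien-1-yl acetate (C-8 epimers) | CC(=O)OC/C=C(C)/CC/C=C(C)/C(C/C=C(C)/C[C@@H]1OC(=O)C(C)(C)[C@H]1O)S(=O)(=O)c1ccccc1 | intermediate
14 | cesium (3R,4S,6E,10E,14E)-3,4,16-trihydroxy-2,2,6,10,14-pentamethyl-9-(phenylsulfonyl)hexadeca-6,10,14-trienoate (C-9 epimers) | OC/C=C(C)/CC/C=C(C)/C(C/C=C(C)/C[C@H](O)[C@H](O)C(C)(C)C(=O)[O-])S(=O)(=O)c1ccccc1.[Cs+] | intermediate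
15 | (2R,3S,4aS,5R,8aS)-5-[(3E)-5-hydroxy-3-methylpent-3-en-1-yl]-1,1,4a,6-tetramethyl-1,2,3,4,4a,5,8,8a-octahydronaphthalene-2,3-diol; in labdane numbering (2S,3R,5S,9R,10S)-labda-7,13E-diene-2,3,15-triol | OC/C=C(\C)CC[C@@H]1C(C)=CC[C@@H]2C(C)(C)[C@@H](O)[C@@H](O)C[C@@]12C | intermediate
16 | (2E)-5-[(1R,4aS,6R,7S,8aS)-6,7-dihydroxy-2,5,5,8a-tetramethyl-1,4,4a,5,6,7,8,8a-octahydronaphthalen-1-yl]-3-methylpent-2-en-1-yl acetate; in labdane numbering (2S,3R,5S,9R,10S)-2,3-dihydroxylabda-7,13E-dien-15-yl acetate | CC(=O)OC/C=C(\C)CC[C@@H]1C(C)=CC[C@@H]2C(C)(C)[C@@H](O)[C@@H](O)C[C@@]12C | target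

**Step count and risks**
Total steps: 11. Longest linear sequence: 11 (1 → 16); 4 and 8 enter as bought materials.

Three steps most likely to fail:

Step 5 (the same concern applies to step 2): the SN2' sulfination may give E/Z or branched/linear mixtures, and the preceding chlorination must discriminate three alkenes. Fallback, setting out from 5 and coming back at 7: allylic oxidation of the terminal (E)-methyl group with SeO2 (cat.)/t-BuOOH gives (2E,6E,10E)-12-hydroxy-3,7,11-trimethyl-8-(phenylsulfonyl)dodeca-2,6,10-trien-1-yl acetate F1 with the E geometry fixed by the ene/[2,3] mechanism. CBr4/PPh3 converts it into (2E,6E,10E)-12-bromo-3,7,11-trimethyl-8-(phenylsulfonyl)dodeca-2,6,10-trien-1-yl acetate F2. Direct SN2 with PhSO2Na in DMF at 25 °C then gives 7 without allylic transposition.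

Step 6: the lithiated bis-sulfone may add sluggishly to the hindered silyloxy lactone, or proton transfer may erode the C-12 selectivity. Fallback, setting out from 8 and coming back at 10: open 8 with MeNH(OMe)·HCl/AlMe3 to the Weinreb amide (2R)-2,4-dihydroxy-N-methoxy-N,3,3-trimethylbutanamide F3. Silylate both hydroxyls (Et3SiOTf, 2,6-lutidine) to (2R)-N-methoxy-N,3,3-trimethyl-2,4-bis(triethylsilyloxy)butanamide F4. Acylate lithiated 7 with this acyclic, more electrophilic donor, whose chelated tetrahedral intermediate prevents over-addition, to give (2E,6E,10E,14R)-3,7,11,15,15-pentamethyl-13-oxo-8,12-bis(phenylsulfonyl)-14,16-bis(triethylsilyloxy)hexadeca-2,6,10-trien-1-yl acetate F5. HF·pyridine removes both silyl groups and gives 10.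

Step 10 (the new cascade): sulfinate build-up can quench the photocatalyst, the second ring closure may lag, and sulfonyl loss is slower from the C-8 epimer whose C–S bond ends up equatorial. Fallback with known reaction types, setting out from 13 and coming back at 15: saponify 13 with CsOH·H2O as in step 10, then run the known photoredox/cobaloxime decarboxylative desaturation (4CzIPN, Co(dmgH)2(py)Cl 10 mol %, 0.1 M, blue LEDs). Here divalent cobalt intercepts the tertiary radical before it cyclises and gives the isopropenyl triol (2E,6E,10E,13S,14R)-3,7,11,15-tetramethyl-8-(phenylsulfonyl)hexadeca-2,6,10,15-tetraene-1,13,14-triol F6. Hydrogen-atom transfer from an iron hydride (Fe(acac)3, PhSiH3, EtOH, 25 °C), the established thermal way to start radical polyene cyclisations from a 1,1-disubstituted alkene, regenerates the same C-4 radical without photocatalyst or carboxylate. The chain is carried on to 15 with the same sulfonyl loss.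

**Further compounds**
F1 | step 5 | (2E,6E,10E)-12-hydroxy-3,7,11-trimethyl-8-(phenylsulfonyl)dodeca-2,6,10-trien-1-yl acetate | CC(=O)OC/C=C(C)/CC/C=C(C)/C(C/C=C(C)/CO)S(=O)(=O)c1ccccc1
F2 | step 5 | (2E,6E,10E)-12-bromo-3,7,11-trimethyl-8-(phenylsulfonyl)dodeca-2,6,10-trien-1-yl acetate | CC(=O)OC/C=C(C)/CC/C=C(C)/C(C/C=C(C)/CBr)S(=O)(=O)c1ccccc1
F3 | step 6 | (2R)-2,4-dihydroxy-N-methoxy-N,3,3-trimethylbutanamide | CON(C)C(=O)[C@H](O)C(C)(C)CO
F4 | step 6 | (2R)-N-methoxy-N,3,3-trimethyl-2,4-bis(triethylsilyloxy)butanamide | CON(C)C(=O)[C@H](O[Si](CC)(CC)CC)C(C)(C)CO[Si](CC)(CC)CC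
F5 | step 6 | (2E,6E,10E,14R)-3,7,11,15,15-pentamethyl-13-oxo-8,12-bis(phenylsulfonyl)-14,16-bis(triethylsilyloxy)hexadeca-2,6,10-trien-1-yl acetate | CC(=O)OC/C=C(C)/CC/C=C(C)/C(C/C=C(C)/C(S(=O)(=O)c1ccccc1)C(=O)[C@H](O[Si](CC)(CC)CC)C(C)(C)CO[Si](CC)(CC)CC)S(=O)(=O)c1ccccc1
F6 | step 10 | (2E,6E,10E,13S,14R)-3,7,11,15-tetramethyl-8-(phenylsulfonyl)hexadeca-2,6,10,15-tetraene-1,13,14-triol | OC/C=C(C)/CC/C=C(C)/C(C/C=C(C)/C[C@H](O)[C@H](O)C(C)=C)S(=O)(=O)c1ccccc1
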